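## Retrosynthetic overview
1. Alectorialic acid comes from its bis-MOM ether/tert-butyl ester by acidolysis. The internal benzyl ester rules out hydrogenolysis and base.
2. Key cut: the ring-B aryl–CH2 bond, not the ester C–O bond. This is the only dissonant (1,4-O,O) link in the molecule. It leads back to a ring-B aryl iodide and a ring-A aroyloxymethylstannane, an acyloxymethyl-anion (d1) equivalent that carries all of ring A.
3. The stannane comes from orsellinic acid and Bu3SnCH2I (O-alkylation), followed by Mg-mediated ortho-formylation at C3.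
4. The iodide comes from 2-methylresorcinol by MOM protection, sterically controlled Ir C–H borylation/iododeboronation meta to both oxygens, then ortho-lithiation/Boc2O.
5. Rings: none is built. Both benzene rings are bought, decorated in two parallel branches and joined in the penultimate step.

Assumption: the SMILES contains no stereocentre and no stereogenic double bond, so the target is achiral and no stereocontrol is needed.

## Route

**Step 1**
Reactants: 1 orsellinic acid (2,4-dihydroxy-6-methylbenzoic acid); 2 tributyl(iodomethyl)stannane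
Product: 3 (tributylstannyl)methyl 2,4-dihydroxy-6-methylbenzoate
Conditions: KHCO3 (1.1 equiv), DMF, rt, 12 h
Reagents that add atoms: none
Why: Carboxylate SN2 O-alkylation, in which KHCO3 ionises only the CO2H (the phenols stay protonated) and the primary α-stannyl iodide is a good SN2 partner, so the ester forms at room temperature without decarboxylation of 1; no stereocentre is formed.

**Step 2**
Reactants: 3 (tributylstannyl)methyl 2,4-dihydroxy-6-methylbenzoate
Product: 5 (tributylstannyl)methyl 3-formyl-2,4-dihydroxy-6-methylbenzoate, via 3-hydroxymethyl intermediate 4 (not isolated)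
Conditions: MgCl2 (3 equiv), Et3N (6 equiv), (CH2O)n (8 equiv), MeCN, 75 °C, 4 h; cold 5 % citric acid
Reagents that add atoms: formaldehyde (from paraformaldehyde), C=O
Why: Casnati–Skattebøl magnesium-mediated ortho-formylation, in which C3 lies ortho to both magnesium phenolates (chelated β-resorcylates substitute there, and C5 is also shielded by the 6-methyl), a second CH2O oxidises alkoxide 4 by hydride transfer, and the basic, weakly Lewis-acidic medium leaves the sp3 C–Sn bond and the hindered ester intact.

**Step 3**
Reactants: 6 2-methylresorcinol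
Product: 7 1,3-bis(methoxymethoxy)-2-methylbenzene
Conditions: NaH (2.4 equiv), MOMCl (2.4 equiv), DMF, 0 °C to rt
Reagents that add atoms: chloromethyl methyl ether, COCCl
Why: Williamson-type O-alkylation of both phenolates installs two acid-labile groups that tolerate Ir, Cu, LDA and Pd and that later direct lithiation.

**Step 4**
Reactants: 7 1,3-bis(methoxymethoxy)-2-methylbenzene
Product: 9 5-iodo-1,3-bis(methoxymethoxy)-2-methylbenzene, via aryl pinacolboronate 8 (not isolated)
Conditions: [Ir(OMe)(cod)]2 (1.5 mol %), dtbpy (3 mol %), B2pin2 (1.0 equiv), THF, 80 °C; evaporate; CuI (10 mol %), 1,10-phenanthroline (20 mol %), KI (1.5 equiv), MeOH–H2O 4:1, air, 80 °C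
Reagents that add atoms: bis(pinacolato)diboron, CC1(C)OB(OC1(C)C)B1OC(C)(C)C(C)(C)O1 (its boryl group stays only in 8); potassium iodide, [K+].[I-]
Why: Sterically controlled Ir-catalysed C–H borylation of a 1,2,3-trisubstituted arene reaches only C5–H, the one C–H with no ortho substituent and a site that electrophilic halogenation cannot reach, and the Cu-catalysed aerobic iododeboronation is non-acidic, so the MOM ethers survive.

**Step 5**
Reactants: 9 5-iodo-1,3-bis(methoxymethoxy)-2-methylbenzene
Product: 11 tert-butyl 6-iodo-2,4-bis(methoxymethoxy)-3-methylbenzoate, via aryllithium 10 (not isolated)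
Conditions: LDA (commercial solution, 1.2 equiv), THF, −78 °C, 45 min; Boc2O (1.6 equiv), −78 to −20 °C; H2O
Reagents that add atoms: di-tert-butyl dicarbonate, CC(C)(C)OC(=O)OC(=O)OC(C)(C)C; lithium diisopropylamide, [Li+].CC(C)[N-]C(C)C (its lithium stays only in 10)
Why: Directed ortho-metalation, in which the two remaining ring C–H bonds are equivalent by symmetry and each is flanked by OMOM (Li-coordinating) and iodine (acidifying), so the amide base deprotonates without C–I exchange, the 2-iodoaryllithium holds at −78 °C, and acylation by Boc2O gives the tert-butyl ester directly.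

**Step 6 (key step)**
Reactants: 5 (tributylstannyl)methyl 3-formyl-2,4-dihydroxy-6-methylbenzoate (1.3 equiv); 11 tert-butyl 6-iodo-2,4-bis(methoxymethoxy)-3-methylbenzoate
Product: 12 [2-(tert-butoxycarbonyl)-3,5-bis(methoxymethoxy)-4-methylphenyl]methyl 3-formyl-2,4-dihydroxy-6-methylbenzoate
Conditions: Pd(PPh3)4 (10 mol %), CuI (20 mol %), degassed 1,4-dioxane, 90 °C, 16 h
Reagents that add atoms: none
Why: Proposed new method: a Migita–Kosugi–Stille coupling in which tin delivers a complete aroyloxymethyl group, so that the O-bearing CH2 (by nature a formaldehyde-type acceptor carbon) acts as an acyloxymethyl-anion (d1) equivalent towards the C–I carbon of 11 (itself an acceptor site, β to the ester C=O and meta to both oxygens) by oxidative addition of the ester-activated aryl iodide, selective Sn-to-Pd transfer of the α-oxygenated CH2 over butyl (the acyl C=O can bind Pd, there is no β-hydrogen, and CuI in dioxane only scavenges free PPh3) and reductive elimination, all under neutral base-free conditions that spare the free phenols, CHO, MOM ethers, tert-butyl ester and hindered aryl ester; the closest known reaction types are the Pd-catalysed hydroxymethylation of aryl halides with Bu3SnCH2OH and Pd/Cu couplings of α-acyloxy- and α-alkoxystannanes; no stereocentre is formed.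

**Step 7**
Reactants: 12 protected benzyl ester
Product: 13 alectorialic acid, 2,4-dihydroxy-6-{[(3-formyl-2,4-dihydroxy-6-methylbenzoyl)oxy]methyl}-3-methylbenzoic acid
Conditions: TFA–CH2Cl2–H2O 10:20:1, 0 °C to rt, 2 h; evaporate cold, crystallise
Reagents that add atoms: none
Why: Global acidolysis (AAL1 loss of the tert-butyl group and acetal hydrolysis of both MOM ethers), which spares the internal benzyl ester because its benzylic cation would be meta to both oxygens and ortho to a carboxyl, while the short cold exposure limits protodecarboxylation and lactonisation to the phthalide.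

## Compound list
1 | orsellinic acid | Cc1cc(O)cc(O)c1C(=O)O | starting material
2 | tributyl(iodomethyl)stannane | CCCC[Sn](CI)(CCCC)CCCC | starting material
3 | (tributylstannyl)methyl 2,4-dihydroxy-6-methylbenzoate | CCCC[Sn](CCCC)(CCCC)COC(=O)c1c(C)cc(O)cc1O | intermediate
4 | (tributylstannyl)methyl 2,4-dihydroxy-3-(hydroxymethyl)-6-methylbenzoate (present as its magnesium salt, not isolated) | CCCC[Sn](CCCC)(CCCC)COC(=O)c1c(C)cc(O)c(CO)c1O | intermediate
5 | (tributylstannyl)methyl 3-formyl-2,4-dihydroxy-6-methylbenzoate | CCCC[Sn](CCCC)(CCCC)COC(=O)c1c(C)cc(O)c(C=O)c1O | intermediate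
6 | 2-methylresorcinol | Cc1c(O)cccc1O | starting material
7 | 1,3-bis(methoxymethoxy)-2-methylbenzene | COCOc1cccc(OCOC)c1C | intermediate
8 | 2-[3,5-bis(methoxymethoxy)-4-methylphenyl]-4,4,5,5-tetramethyl-1,3,2-dioxaborolane (not isolated) | COCOc1cc(B2OC(C)(C)C(C)(C)O2)cc(OCOC)c1C | intermediate
9 | 5-iodo-1,3-bis(methoxymethoxy)-2-methylbenzene | COCOc1cc(I)cc(OCOC)c1C | intermediate
10 | [6-iodo-2,4-bis(methoxymethoxy)-3-methylphenyl]lithium (not isolated) | [Li]c1c(I)cc(OCOC)c(C)c1OCOC | intermediate
11 | tert-butyl 6-iodo-2,4-bis(methoxymethoxy)-3-methylbenzoate | CC(C)(C)OC(=O)c1c(I)cc(OCOC)c(C)c1OCOC | intermediate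
12 | [2-(tert-butoxycarbonyl)-3,5-bis(methoxymethoxy)-4-methylphenyl]methyl 3-formyl-2,4-dihydroxy-6-methylbenzoate | Cc1cc(O)c(C=O)c(O)c1C(=O)OCc1cc(OCOC)c(C)c(OCOC)c1C(=O)OC(C)(C)C | intermediate
13 | alectorialic acid | Cc1cc(O)c(C=O)c(O)c1C(=O)OCc1cc(O)c(C)c(O)c1C(=O)O | target

## Counts and risks
Total step count: 7.
Longest linear sequence: 5 (steps 3, 4, 5, 6, 7).

**Step 6 (transfer of the full aroyloxymethyl group from tin).** Possible failures are slow sp3 transmetalation, butyl transfer and protodestannylation.
- The fallback sets out from 11 and comes back at 12.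
- The d1 unit is transferred in its simplest form. Pd-catalysed coupling of 11 with commercial (tributylstannyl)methanol (Pd(PPh3)4, dioxane, 90 °C) gives tert-butyl 6-(hydroxymethyl)-2,4-bis(methoxymethoxy)-3-methylbenzoate F1.
- The halves are then joined at oxygen. Mitsunobu esterification of F1 with orsellinic acid 1 (PPh3, DIAD, THF, 0 °C; the carboxylic acid reacts ahead of the phenols) gives [2-(tert-butoxycarbonyl)-3,5-bis(methoxymethoxy)-4-methylphenyl]methyl 2,4-dihydroxy-6-methylbenzoate F2.
- Mg-mediated ortho-formylation of F2 can only act on the ring that carries free phenols, and it gives 12.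

**Step 2 (C3 versus C5 selectivity and conversion of the formylation).**
- The fallback sets out from 1 and comes back at 5.
- The aldehyde is installed before tin is present, using a chelating Lewis acid.
- BnBr/KHCO3/DMF gives benzyl 2,4-dihydroxy-6-methylbenzoate F3.
- Rieche formylation (Cl2CHOMe, TiCl4, CH2Cl2, −10 °C) gives benzyl 3-formyl-2,4-dihydroxy-6-methylbenzoate F4, which is separated from any 5-formyl isomer.
- Brief hydrogenolysis (H2, Pd/C, EtOAc) gives haematommic acid F5.
- Alkylation of F5 with 2 under the conditions of step 1 gives 5.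

**Step 5 (LDA on an aryl iodide).** Possible failures are incomplete deprotonation, iodine scrambling, aryne formation and slow trapping by bulky Boc2O.
- The fallback sets out from 7 and comes back at 11, bypassing 9.
- The carboxyl group is installed first and then serves as the directing group.
- n-BuLi/THF at 0 °C followed by CO2 gives 2,4-bis(methoxymethoxy)-3-methylbenzoic acid F6.
- Carboxylate-directed ortho-lithiation (s-BuLi/TMEDA, 2.2 equiv, THF, −78 °C) followed by I2 gives 6-iodo-2,4-bis(methoxymethoxy)-3-methylbenzoic acid F7.
- Neutral esterification with N,N-dimethylformamide di-tert-butyl acetal (toluene, 80 °C) gives 11.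

## Further compounds
F1 | step 6 | tert-butyl 6-(hydroxymethyl)-2,4-bis(methoxymethoxy)-3-methylbenzoate | CC(C)(C)OC(=O)c1c(CO)cc(OCOC)c(C)c1OCOC
F2 | step 6 | [2-(tert-butoxycarbonyl)-3,5-bis(methoxymethoxy)-4-methylphenyl]methyl 2,4-dihydroxy-6-methylbenzoate | Cc1cc(O)cc(O)c1C(=O)OCc1cc(OCOC)c(C)c(OCOC)c1C(=O)OC(C)(C)C
F3 | step 2 | benzyl 2,4-dihydroxy-6-methylbenzoate | Cc1cc(O)cc(O)c1C(=O)OCc1ccccc1
F4 | step 2 | benzyl 3-formyl-2,4-dihydroxy-6-methylbenzoate | Cc1cc(O)c(C=O)c(O)c1C(=O)OCc1ccccc1
F5 | step 2 | haematommic acid (3-formyl-2,4-dihydroxy-6-methylbenzoic acid) | Cc1cc(O)c(C=O)c(O)c1C(=O)O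
F6 | step 5 | 2,4-bis(methoxymethoxy)-3-methylbenzoic acid | COCOc1ccc(C(=O)O)c(OCOC)c1C
F7 | step 5 | 6-iodo-2,4-bis(methoxymethoxy)-3-methylbenzoic acid | COCOc1cc(I)c(C(=O)O)c(OCOC)c1C
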